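## Retrosynthetic overview

1. The acid and phenol are unmasked last. The (E)-trisubstituted alkene and the aryl–CH2 bond come from one operation: carboalumination of a terminal alkyne on the bicyclic fragment and Pd-catalysed coupling with a benzylic bromide made from methyl 4-hydroxy-3-methylbenzoate.
2. Key disconnection: the 7-oxabicyclo[2.2.1]heptane is opened at two bonds at once, C5–C6 (the CH2–CH2 bond) and O7–C1 (oxygen to the methyl-bearing bridgehead). This leads back to an acyclic 2-(tert-alkyl)oxirane carrying an isopropenyl group; in the forward sense one Lewis-acid step closes the carbocycle first and the oxygen bridge second.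
3. Enabling feature: O7 spans C1 and C4, that is 1,4 across the six-membered carbocycle C1–C6. C1 is the methyl-bearing carbon that an isopropenyl group turns into a tertiary cation. The oxygen-bearing C4 lies next to the quaternary C3 (gem-dimethyl), which shields the internal oxirane carbon and leaves the oxirane CH2 (future C5) as the only electrophilic site.
4. Stereochemistry: C2 comes from C5 of (S)-carvone (1,4-reduction, Baeyer–Villiger ring expansion, gem-dimethylation of the lactone, alkyne formation). C4 comes from a CBS reduction of a chloromethyl ketone. C1 is dictated by the bridge.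

Key step: step 9

Remark on the chemistry: compounds 2 to 6 are carried as mixtures at the methyl-bearing carbon that becomes the ketone carbon of 7, so that centre is left undefined in their SMILES.

## Route

Step 1
Reactants: 1 (S)-(+)-carvone, (5S)-2-methyl-5-(prop-1-en-2-yl)cyclohex-2-en-1-one
Product: 2 (5S)-2-methyl-5-(prop-1-en-2-yl)cyclohexan-1-one (dihydrocarvone, both C2 epimers)
Conditions: Li[HB(s-Bu)3] (1.1 equiv), THF, −78 °C; then H2O, −78 °C → rt
Reagents that add atoms: none
Why: Conjugate (1,4) hydride reduction of the β-unsubstituted enone by the bulky trialkylborohydride and protonation of the enolate should give the saturated ketone; C5 is untouched and the new C2 centre is an inconsequential mixture that is erased in step 5.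

Step 2
Reactants: 2 (5S)-2-methyl-5-(prop-1-en-2-yl)cyclohexan-1-one
Product: 3 (4S)-7-methyl-4-(prop-1-en-2-yl)oxepan-2-one (both C7 epimers)
Conditions: Me3SiOOSiMe3 (1.5 equiv), Me3SiOTf (0.1 equiv), CH2Cl2, −78 → −30 °C
Reagents that add atoms: bis(trimethylsilyl) peroxide, C[Si](C)(C)OO[Si](C)(C)C
Why: Baeyer–Villiger oxidation should insert oxygen on the side of the more substituted (secondary) α-carbon with retention, and the silyl peroxide is chosen because it oxidises ketones without epoxidising an isolated alkene such as the isopropenyl group.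

Step 3
Reactants: 3 (4S)-7-methyl-4-(prop-1-en-2-yl)oxepan-2-one
Product: 5 (4R)-3,3,7-trimethyl-4-(prop-1-en-2-yl)oxepan-2-one, via monomethyl lactone 4 (not isolated)
Conditions: LiN(i-Pr)2 (1.1 equiv), THF, −78 °C; MeI (1.05 equiv); then LiN(i-Pr)2 (1.3 equiv), DMPU, −78 °C; MeI (2 equiv), −78 → −20 °C
Reagents that add atoms: iodomethane, CI
Why: Two successive lactone enolate alkylations at the only enolisable position (C3) should install the gem-dimethyl group; C4 is β to the carbonyl and cannot epimerise (its descriptor changes from S to R only because the CIP priorities change), and no new stereocentre remains once C3 is quaternary.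

Step 4
Reactants: 5 (4R)-3,3,7-trimethyl-4-(prop-1-en-2-yl)oxepan-2-one
Product: 6 methyl (3R)-6-hydroxy-2,2-dimethyl-3-(prop-1-en-2-yl)heptanoate (both C6 epimers)
Conditions: NaOMe (0.2 equiv), MeOH, 50 °C; AcOH (0.2 equiv) before concentration
Reagents that add atoms: methanol, CO
Why: Methoxide-catalysed transesterification (methanolysis) of the seven-membered lactone in neat methanol should release the secondary alcohol and the methyl ester without touching C3.

Step 5
Reactants: 6 methyl (3R)-6-hydroxy-2,2-dimethyl-3-(prop-1-en-2-yl)heptanoate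
Product: 7 methyl (3R)-2,2-dimethyl-6-oxo-3-(prop-1-en-2-yl)heptanoate
Conditions: [N(n-Pr)4][RuO4] (5 mol %), N-methylmorpholine N-oxide (1.5 equiv), 4 Å MS, CH2Cl2, rt
Reagents that add atoms: none
Why: Ley–Griffith oxidation of the secondary alcohol is neutral, should leave the alkene and the ester alone, and removes the stereo-mixture at the carbinol carbon.

Step 6
Reactants: 7 methyl (3R)-2,2-dimethyl-6-oxo-3-(prop-1-en-2-yl)heptanoate
Product: 9 methyl (3R)-2,2-dimethyl-3-(prop-1-en-2-yl)hept-6-ynoate, via enol phosphate 8 (not isolated)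
Conditions: LiN(i-Pr)2 (1.1 equiv), THF, −78 °C; ClP(O)(OEt)2 (1.15 equiv), −78 → 0 °C; then LiN(i-Pr)2 (2.3 equiv), −78 °C → rt; H2O
Reagents that add atoms: none
Why: Kinetic deprotonation of the methyl ketone at CH3, O-phosphorylation and base-induced elimination of the enol phosphate is the established conversion of methyl ketones into terminal alkynes, and the ester should survive because it has no α-hydrogen and is neopentyl-hindered.

Step 7
Reactants: 9 methyl (3R)-2,2-dimethyl-3-(prop-1-en-2-yl)hept-6-ynoate
Product: 10 (4R)-1-chloro-3,3-dimethyl-4-(prop-1-en-2-yl)oct-7-yn-2-one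
Conditions: ICH2Cl (3 equiv), MeLi·LiBr (4 equiv, slow addition), THF/Et2O, −78 °C; AcOH quench at −78 °C
Reagents that add atoms: chloroiodomethane, ClCI
Why: Chloromethyllithium generated in situ by iodine–lithium exchange should add once to the ester because the tetrahedral lithium alkoxide is stable at −78 °C (the known ester to chloromethyl ketone homologation); one equivalent of MeLi is spent on the alkyne C–H, which is restored on quenching.

Step 8
Reactants: 10 (4R)-1-chloro-3,3-dimethyl-4-(prop-1-en-2-yl)oct-7-yn-2-one
Product: 12 (2R)-2-[(3R)-2-methyl-3-(prop-1-en-2-yl)hept-6-yn-2-yl]oxirane, via chlorohydrin 11 (not isolated)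
Conditions: (R)-1-methyl-3,3-diphenyltetrahydro-1H,3H-pyrrolo[1,2-c][1,3,2]oxazaborole (the (R)-methyl CBS catalyst, 0.2 equiv), catecholborane (1.5 equiv), toluene, −78 → −30 °C; then 2 M aq. NaOH, MeOH, 0 °C → rt
Reagents that add atoms: none
Why: Corey–Bakshi–Shibata reduction with the (R)-oxazaborolidine should deliver hydride to the face that gives the (2R)-chlorohydrin, with the tert-alkyl group as the large and CH2Cl as the small substituent (the same spatial sense as (S)-1-phenylethanol from acetophenone); catecholborane does not hydroborate the alkene or alkyne at this temperature, and hydroxide then closes the oxirane by Williamson displacement at CH2Cl without touching the carbinol configuration.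

Step 9
Reactants: 12 (2R)-2-[(3R)-2-methyl-3-(prop-1-en-2-yl)hept-6-yn-2-yl]oxirane
Product: 13 (1R,2S,4S)-2-(but-3-yn-1-yl)-1,3,3-trimethyl-7-oxabicyclo[2.2.1]heptane
Conditions: BF3·OEt2 (0.3 equiv), CH2Cl2 (0.01 M), −78 → −20 °C; Et3N, then aq. NaHCO3
Reagents that add atoms: none
Why: Proposed new method: BF3 bound to the oxirane oxygen makes the oxirane CH2 an SN2-type electrophile, the CH2 terminus of the isopropenyl group attacks it anti to the breaking C–O bond through a chair-like six-membered transition state, and the tertiary cyclohexyl cation so formed is captured across the ring by the boron-bound alkoxide, so that the CH2–CH2 bond and the O–C(quaternary) bond arise in one cationic cascade. The closest known reaction type is the Lewis-acid epoxide-initiated cation–olefin cyclisation of epoxy-polyenes, where capture of the cyclohexyl cation by the former epoxide oxygen to give 7-oxabicyclo[2.2.1]heptanes is a known termination, together with the 6-endo Friedel–Crafts cyclisation of terminal aryl-alkyl epoxides at the oxirane CH2; what is new is C–C bond formation by an alkene at the primary carbon of a monosubstituted oxirane. The carbocycle closes 6-endo-trig on the alkene with endo opening of the oxirane (both oxirane carbons end in the ring), and the oxygen bridge closes as a transannular 1,4-capture (a five-membered closure, 5-exo on the trigonal cation) through a boat conformer. C2 and C4 of the product are carried over unchanged from 12 because neither the C–O bond at the carbinol carbon nor any bond at the side-chain carbon is broken, and the new quaternary centre C1 can only be (R) because the tethered oxygen reaches the cation from its own face, which also places the side chain exo. The selectivity needed is attack at the oxirane CH2 and Markovnikov use of the alkene: the internal oxirane carbon is neopentylic (next to the gem-dimethyl carbon) and would give a five-membered ring, the 1,1-disubstituted alkene is nucleophilic only at CH2 and gives a tertiary cation, the quaternary carbon gives a Thorpe–Ingold assist, and the terminal alkyne is a far poorer π-nucleophile. The bridged ether is also the thermodynamic sink, since any cyclohexenol formed by proton loss can re-enter through the same cation under the reaction conditions.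

Step 10
Reactants: 14 methyl 4-hydroxy-3-methylbenzoate
Product: 15 methyl 4-[(tert-butyldimethylsilyl)oxy]-3-methylbenzoate
Conditions: t-BuMe2SiCl (1.2 equiv), imidazole (2.5 equiv), DMF, rt
Reagents that add atoms: tert-butyldimethylsilyl chloride, C[Si](C)(Cl)C(C)(C)C
Why: Imidazole-promoted silylation of the phenol masks it for the radical bromination and the organometallic coupling.

Step 11
Reactants: 15 methyl 4-[(tert-butyldimethylsilyl)oxy]-3-methylbenzoate
Product: 16 methyl 3-(bromomethyl)-4-[(tert-butyldimethylsilyl)oxy]benzoate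
Conditions: N-bromosuccinimide (1.05 equiv), 2,2'-azobis(2-methylpropionitrile) (5 mol %), PhCF3, 85 °C
Reagents that add atoms: N-bromosuccinimide, BrN1C(=O)CCC1=O
Why: Wohl–Ziegler radical bromination should take place at the only benzylic C–H position, the ester-bearing ring being deactivated enough to resist electrophilic bromination.

Step 12
Reactants: 13 (1R,2S,4S)-2-(but-3-yn-1-yl)-1,3,3-trimethyl-7-oxabicyclo[2.2.1]heptane; 16 methyl 3-(bromomethyl)-4-[(tert-butyldimethylsilyl)oxy]benzoate
Product: 18 methyl 4-[(tert-butyldimethylsilyl)oxy]-3-{(2E)-3-methyl-5-[(1R,2S,4S)-1,3,3-trimethyl-7-oxabicyclo[2.2.1]heptan-2-yl]pent-2-en-1-yl}benzoate, via alkenylalane 17 (not isolated)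
Conditions: AlMe3 (2.2 equiv), Cp2ZrCl2 (0.25 equiv), CH2Cl2, 0 °C → rt; excess AlMe3 and solvent removed in vacuo; then 16 (1.0 equiv), Pd(PPh3)4 (5 mol %), THF, rt
Reagents that add atoms: trimethylaluminium, C[Al](C)C
Why: Zirconium-catalysed carboalumination (Negishi) should add Me and Al syn across the terminal alkyne with Al on the terminal carbon, and palladium-catalysed cross-coupling of the resulting (E)-alkenylalane with the benzylic bromide proceeds with retention, which fixes the E-trisubstituted alkene.

Step 13
Reactants: 18 methyl 4-[(tert-butyldimethylsilyl)oxy]-3-{(2E)-3-methyl-5-[(1R,2S,4S)-1,3,3-trimethyl-7-oxabicyclo[2.2.1]heptan-2-yl]pent-2-en-1-yl}benzoate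
Product: 19 4-hydroxy-3-{(2E)-3-methyl-5-[(1R,2S,4S)-1,3,3-trimethyl-7-oxabicyclo[2.2.1]heptan-2-yl]pent-2-en-1-yl}benzoic acid (CNP0422247.1)
Conditions: LiOH·H2O (6 equiv), THF/MeOH/H2O, 50 °C; then 1 M HCl to pH 4 at 0 °C
Reagents that add atoms: lithium hydroxide, [Li+].[OH-]
Why: Hydroxide should saponify the methyl ester and cleave the aryl silyl ether (phenoxide is a good leaving group on silicon), and mild acidification liberates the acid without exposing the prenyl-type phenol or the bridged ether to strong acid.

## Compound list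

1 | (S)-(+)-carvone, (5S)-2-methyl-5-(prop-1-en-2-yl)cyclohex-2-en-1-one | CC1=CC[C@@H](CC1=O)C(C)=C | starting material
2 | (5S)-2-methyl-5-(prop-1-en-2-yl)cyclohexan-1-one (both C2 epimers) | CC1CC[C@@H](CC1=O)C(C)=C | intermediate
3 | (4S)-7-methyl-4-(prop-1-en-2-yl)oxepan-2-one (both C7 epimers) | CC1CC[C@@H](CC(=O)O1)C(C)=C | intermediate
4 | (4S)-3,7-dimethyl-4-(prop-1-en-2-yl)oxepan-2-one (mixture at C3 and C7) | CC1CC[C@@H](C(C)C(=O)O1)C(C)=C | intermediate (not isolated)
5 | (4R)-3,3,7-trimethyl-4-(prop-1-en-2-yl)oxepan-2-one (both C7 epimers) | CC1CC[C@@H](C(C)(C)C(=O)O1)C(C)=C | intermediate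
6 | methyl (3R)-6-hydroxy-2,2-dimethyl-3-(prop-1-en-2-yl)heptanoate (both C6 epimers) | COC(=O)C(C)(C)[C@H](CCC(C)O)C(C)=C | intermediate
7 | methyl (3R)-2,2-dimethyl-6-oxo-3-(prop-1-en-2-yl)heptanoate | COC(=O)C(C)(C)[C@H](CCC(C)=O)C(C)=C | intermediate
8 | methyl (3R)-6-[(diethoxyphosphoryl)oxy]-2,2-dimethyl-3-(prop-1-en-2-yl)hept-6-enoate | COC(=O)C(C)(C)[C@H](CCC(=C)OP(=O)(OCC)OCC)C(C)=C | intermediate (not isolated)
9 | methyl (3R)-2,2-dimethyl-3-(prop-1-en-2-yl)hept-6-ynoate | COC(=O)C(C)(C)[C@H](CCC#C)C(C)=C | intermediate
10 | (4R)-1-chloro-3,3-dimethyl-4-(prop-1-en-2-yl)oct-7-yn-2-one | ClCC(=O)C(C)(C)[C@H](CCC#C)C(C)=C | intermediate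
11 | (2R,4R)-1-chloro-3,3-dimethyl-4-(prop-1-en-2-yl)oct-7-yn-2-ol | ClC[C@H](O)C(C)(C)[C@H](CCC#C)C(C)=C | intermediate (not isolated)
12 | (2R)-2-[(3R)-2-methyl-3-(prop-1-en-2-yl)hept-6-yn-2-yl]oxirane | C#CCC[C@H](C(C)=C)C(C)(C)[C@@H]1CO1 | intermediate
13 | (1R,2S,4S)-2-(but-3-yn-1-yl)-1,3,3-trimethyl-7-oxabicyclo[2.2.1]heptane | C#CCC[C@H]1C(C)(C)[C@@H]2CC[C@@]1(C)O2 | intermediate
14 | methyl 4-hydroxy-3-methylbenzoate | COC(=O)c1ccc(O)c(C)c1 | starting material
15 | methyl 4-[(tert-butyldimethylsilyl)oxy]-3-methylbenzoate | COC(=O)c1ccc(O[Si](C)(C)C(C)(C)C)c(C)c1 | intermediate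
16 | methyl 3-(bromomethyl)-4-[(tert-butyldimethylsilyl)oxy]benzoate | COC(=O)c1ccc(O[Si](C)(C)C(C)(C)C)c(CBr)c1 | intermediate
17 | dimethyl{(1E)-2-methyl-4-[(1R,2S,4S)-1,3,3-trimethyl-7-oxabicyclo[2.2.1]heptan-2-yl]but-1-en-1-yl}alane | C[Al](C)/C=C(\C)CC[C@H]1C(C)(C)[C@@H]2CC[C@@]1(C)O2 | intermediate (not isolated)
18 | methyl 4-[(tert-butyldimethylsilyl)oxy]-3-{(2E)-3-methyl-5-[(1R,2S,4S)-1,3,3-trimethyl-7-oxabicyclo[2.2.1]heptan-2-yl]pent-2-en-1-yl}benzoate | C/C(=C\Cc1cc(C(=O)OC)ccc1O[Si](C)(C)C(C)(C)C)CC[C@H]1C(C)(C)[C@@H]2CC[C@@]1(C)O2 | intermediate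
19 | 4-hydroxy-3-{(2E)-3-methyl-5-[(1R,2S,4S)-1,3,3-trimethyl-7-oxabicyclo[2.2.1]heptan-2-yl]pent-2-en-1-yl}benzoic acid | C/C(=C\Cc1cc(C(=O)O)ccc1O)CC[C@H]1C(C)(C)[C@@H]2CC[C@@]1(C)O2 | target

## Step count and risk

Total step count: 13. Longest linear sequence: 11 (steps 1 to 9, then 12 and 13); the arene fragment takes steps 10 and 11.

The three steps most likely to fail:

**Step 9 (proposed new method).** The Lewis-acid-bound oxirane may rearrange by hydride or methyl shift, or be opened by fluoride, before the alkene attacks. The tertiary cation may also lose a proton instead of being captured by oxygen. The fallback separates the two bond formations and uses radical instead of cationic C–C bond formation. It sets out from 12: LiI and AcOH in THF should open the oxirane at CH2 to give the iodohydrin (2R,4R)-1-iodo-3,3-dimethyl-4-(prop-1-en-2-yl)oct-7-yn-2-ol F1. A cobalt-catalysed alkyl-Heck-type radical cyclisation (Co(dmgH)2(py)Cl, i-Pr2NEt, blue light, MeCN) should then close the six-membered ring; the 6-endo mode is favoured because the 5-exo position is fully substituted and flanked by the quaternary carbon. It should give (1S,3R)-3-(but-3-yn-1-yl)-2,2-dimethyl-4-methylidenecyclohexan-1-ol F2, possibly with its endocyclic olefin isomer. Catalytic p-TsOH in CH2Cl2 should then close the bridge by transannular Markovnikov hydroalkoxylation, and the sequence comes back to the route at 13.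

**Step 7.** Addition of the short-lived carbenoid LiCH2Cl to the α-quaternary, neopentyl-type ester may be slower than decomposition of the carbenoid, so conversion may stay incomplete. The fallback builds the oxirane from the aldehyde and sets its configuration by resolution instead of reduction. It sets out from 9: i-Bu2AlH in toluene at −78 °C should give (3R)-2,2-dimethyl-3-(prop-1-en-2-yl)hept-6-ynal F3. Corey–Chaykovsky methylenation (Me3S+ I−, KN(SiMe3)2, THF, 0 °C) should give 2-[(3R)-2-methyl-3-(prop-1-en-2-yl)hept-6-yn-2-yl]oxirane F4 as both epimers at the oxirane carbon. Hydrolytic kinetic resolution follows, with [N,N'-bis(3,5-di-tert-butylsalicylidene)-1,2-cyclohexanediaminato]cobalt acetate and 0.55 equiv of H2O. The catalyst enantiomer is chosen so that the (2S)-epimer is hydrolysed to (2S,4R)-3,3-dimethyl-4-(prop-1-en-2-yl)oct-7-yne-1,2-diol F5, which is removed by chromatography at the cost of that half of the material. The unreacted epimer is 12, where the sequence comes back to the route.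

**Step 12.** The Lewis-acidic alane and zirconocene medium may ionise the tertiary C–O bond of the oxabicycle or metalate the alkyne C–H, and residual AlMe3 may methylate the benzylic bromide. The fallback replaces the alane by a boronate made under basic copper catalysis. It sets out from 13: copper-catalysed methylboration (CuCl, Xantphos, B2pin2, MeI, NaOt-Bu, THF, rt; syn addition with boron on the terminal carbon) should give 4,4,5,5-tetramethyl-2-{(1E)-2-methyl-4-[(1R,2S,4S)-1,3,3-trimethyl-7-oxabicyclo[2.2.1]heptan-2-yl]but-1-en-1-yl}-1,3,2-dioxaborolane F6. Suzuki–Miyaura coupling of F6 with 16 (Pd(dppf)Cl2, K3PO4, THF/H2O, rt) proceeds with retention and comes back to the route at 18.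

## Further compounds

F1 | step 9 | (2R,4R)-1-iodo-3,3-dimethyl-4-(prop-1-en-2-yl)oct-7-yn-2-ol | IC[C@H](O)C(C)(C)[C@H](CCC#C)C(C)=C
F2 | step 9 | (1S,3R)-3-(but-3-yn-1-yl)-2,2-dimethyl-4-methylidenecyclohexan-1-ol | C#CCC[C@H]1C(C)(C)[C@@H](O)CCC1=C
F3 | step 7 | (3R)-2,2-dimethyl-3-(prop-1-en-2-yl)hept-6-ynal | O=CC(C)(C)[C@H](CCC#C)C(C)=C
F4 | step 7 | 2-[(3R)-2-methyl-3-(prop-1-en-2-yl)hept-6-yn-2-yl]oxirane (both epimers at the oxirane carbon) | C#CCC[C@H](C(C)=C)C(C)(C)C1CO1
F5 | step 7 | (2S,4R)-3,3-dimethyl-4-(prop-1-en-2-yl)oct-7-yne-1,2-diol | OC[C@@H](O)C(C)(C)[C@H](CCC#C)C(C)=C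
F6 | step 12 | 4,4,5,5-tetramethyl-2-{(1E)-2-methyl-4-[(1R,2S,4S)-1,3,3-trimethyl-7-oxabicyclo[2.2.1]heptan-2-yl]but-1-en-1-yl}-1,3,2-dioxaborolane | CC1(C)OB(/C=C(\C)CC[C@H]2C(C)(C)[C@@H]3CC[C@@]2(C)O3)OC1(C)C
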